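Burkinabin C is 4,5-di-O-vanilloylquinic acid (quinic acid numbering throughout). The plan exploits the O3/O4/O5 triad on C3–C4–C5 of the cyclohexane ring. With C3 at the ketone level, C4–C5 is an aldol bond. Cutting it unravels the carbocycle to an acyclic 1,5-keto aldehyde that has one stereocentre (C1) and already carries the O4 vanillate. An L-proline-catalysed 6-enolendo aldol closes the ring and sets C4 and C5 (trans) in one operation. An Evans–Tishchenko reaction with O-benzylvanillin then turns the β-hydroxy ketone into the O5 vanillate and the free axial 3-OH. C1 stems from L-allylglycine by self-regeneration of stereocentres.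

Key step: step 7

Assumption: 1, 4, 5 and 14 are taken as commercially available. The quinic acid numbering (C1 = carbinol carbon bearing the carboxyl group, C3 = free carbinol, C4 and C5 acylated) is also used for the acyclic precursors.

Step 1
Reactants: 1 L-allylglycine
Product: 2 (S)-2-hydroxypent-4-enoic acid
Conditions: NaNO2, 1 M aq. H2SO4, 0 °C to rt
Reagents that add atoms: water (O)
Why: Diazotisation–hydrolysis of an α-amino acid, in which participation of the neighbouring carboxylate causes double inversion, so that the S configuration is retained.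

Step 2
Reactants: 2 (S)-2-hydroxypent-4-enoic acid
Product: 3 (2S,5S)-2-tert-butyl-5-(prop-2-en-1-yl)-1,3-dioxolan-4-one (cis)
Conditions: t-BuCHO, p-TsOH (cat.), H2SO4 (cat.), pentane, reflux, Dean–Stark; chromatographic removal of the minor trans isomer
Reagents that add atoms: pivalaldehyde (CC(C)(C)C=O)
Why: Acid-catalysed acetalisation under equilibrating conditions (first stage of self-regeneration of stereocentres), in which C5 relays its configuration to the new acetal carbon C2 because the cis-2,5-disubstituted ring is the more stable one.

Step 3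
Reactants: 4 3-bromo-2-(bromomethyl)prop-1-ene; 5 4-(benzyloxy)-3-methoxybenzoic acid
Product: 6 2-(bromomethyl)prop-2-en-1-yl 4-(benzyloxy)-3-methoxybenzoate
Conditions: K2CO3, DMF, rt, 4 in threefold excess
Reagents that add atoms: none
Why: SN2 O-alkylation of the potassium carboxylate by the doubly allylic dibromide, where the excess of 4 keeps the reaction at monosubstitution and no stereocentre is involved.

Step 4
Reactants: 3 (2S,5S)-2-tert-butyl-5-(prop-2-en-1-yl)-1,3-dioxolan-4-one; 6 2-(bromomethyl)prop-2-en-1-yl 4-(benzyloxy)-3-methoxybenzoate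
Product: 8 (2S,5R)-2-tert-butyl-5-(prop-2-en-1-yl)-5-{2-[(4-benzyloxy-3-methoxybenzoyl)oxymethyl]prop-2-en-1-yl}-1,3-dioxolan-4-one, via lithium enolate 7 (not isolated)
Conditions: LiN(i-Pr)2, THF, −78 °C; then 6, −78 to −40 °C
Reagents that add atoms: none
Why: Enolate alkylation (second stage of self-regeneration of stereocentres): the planar enolate 7 keeps only the acetal centre, whose tert-butyl group shields one face, so the allylic bromide enters anti to it and the quaternary carbon (future C1) is formed with overall retention, faster than any attack on the aryl ester at this temperature.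

Step 5
Reactants: 8 the alkylated dioxolanone
Product: 9 benzyl (R)-2-hydroxy-2-(prop-2-en-1-yl)-4-{[(4-benzyloxy-3-methoxybenzoyl)oxy]methyl}pent-4-enoate
Conditions: BnOH (5 equiv), BnONa (0.2 equiv), THF, −20 to 0 °C; AcOH quench
Reagents that add atoms: benzyl alcohol (OCc1ccccc1)
Why: Alkoxide-catalysed transesterification: the strained acylal-type carbonyl of the dioxolanone, activated by the α-oxygen and by a hemiacetal leaving group that collapses to pivalaldehyde, should react well before the electron-rich, conjugated vanillate ester, and C1 is not touched.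

Step 6
Reactants: 9 the benzyl ester diene
Product: 11 benzyl (R)-5-[(4-benzyloxy-3-methoxybenzoyl)oxy]-2-hydroxy-4-oxo-2-(2-oxoethyl)pentanoate, via bis-ozonide 10 (not isolated)
Conditions: O3, CH2Cl2, −78 °C (Sudan Red 7B as end-point indicator); Me2S, −78 °C to rt; used without storage
Reagents that add atoms: ozone ([O-][O+]=O)
Why: Ozonolysis (Criegee mechanism) with reductive work-up cleaves both terminal alkenes at once and so unmasks the C5 aldehyde and the C3 ketone, while the ester-deactivated arenes survive if the ozone stream is stopped at the indicator end point.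

Step 7
Reactants: 11 the acyclic keto aldehyde
Product: 13 benzyl (1R,4S,5R)-4-[(4-benzyloxy-3-methoxybenzoyl)oxy]-1,5-dihydroxy-3-oxocyclohexane-1-carboxylate (a protected 4-O-vanilloyl-3-dehydroquinate), via proline enamine 12 (not isolated)
Conditions: L-proline (0.3 equiv), DMSO/H2O 50:1, 0.02 M, rt
Reagents that add atoms: none
Why: L-Proline condenses with the C3 ketone of 11 to the E-enamine 12 (C3=C4, aroyloxy group trans to nitrogen to avoid A(1,3) strain), C4 attacks the C5 aldehyde while the proline carboxylic acid protonates the aldehyde oxygen, and hydrolysis of the iminium ion releases 13 and the catalyst. The closest known reaction type is the proline-catalysed intramolecular aldol of 1,5-dicarbonyl compounds (Hajos–Parrish–Eder–Sauer–Wiechert reaction), joined to the known preference of α-oxygenated ketones to react through the enamine of the oxygenated carbon. The cyclohexane ring closes in the 6-(enolendo)-exo-trig mode, and C4–C5 is the only bond formed. C4 (S) is controlled by the catalyst, since the bond forms on the enamine face that bears the carboxylic acid, in the same sense as in L-proline aldols of hydroxyacetone; C5 (R) is controlled by the tether, which holds C6 near C2 and the aldehyde oxygen near the carboxylic acid, so that O4 and O5 are antiperiplanar in the transition state (trans-diaxial, trans-diequatorial after ring inversion). The step needs regioselectivity, which the chain lengths secure because every other enamine or enol/carbonyl pairing would close a four-membered ring, and face selectivity relative to the fixed C1 centre, which rests on catalyst control. Dilution and a little water should suppress intermolecular aldol reaction and shorten the lifetime of the C3 iminium ion, from which loss of the C1 hydroxyl could start.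

Step 8
Reactants: 13 the cyclic β-hydroxy ketone; 14 4-(benzyloxy)-3-methoxybenzaldehyde (O-benzylvanillin)
Product: 16 benzyl (1S,3R,4R,5R)-4,5-bis[(4-benzyloxy-3-methoxybenzoyl)oxy]-1,3-dihydroxycyclohexane-1-carboxylate, via samarium hemiacetal 15 (not isolated)
Conditions: SmI2 (0.3 equiv) added to 14 (5 equiv), THF, −10 °C, until decolourised; then 13, −10 to 0 °C
Reagents that add atoms: none
Why: Evans–Tishchenko reaction: the secondary 5-OH adds to 14, and within the samarium-bound hemiacetal 15 (ring-inverted chair, O5 axial) hydride passes intramolecularly to the C3 carbonyl on the face that carries O5, which sets C3 anti to C5 (3-OH cis to O4), oxidises the hemiacetal carbon to the O5 vanillate and leaves O3 free, while premixing SmI2 with 14 consumes divalent samarium before the reducible α-acyloxy ketone is added.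

Step 9
Reactants: 16 the fully benzylated diester
Product: 17 Burkinabin C, (1S,3R,4R,5R)-1,3-dihydroxy-4,5-bis[(4-hydroxy-3-methoxybenzoyl)oxy]cyclohexane-1-carboxylic acid
Conditions: H2 (1 atm), 10% Pd/C, THF/EtOH, rt
Reagents that add atoms: none
Why: Catalytic hydrogenolysis removes the two aryl benzyl ethers and the benzyl ester under neutral conditions, which avoids the base-promoted acyl migration typical of acylquinic acids and leaves all four stereocentres untouched.

Compound list
1 | L-allylglycine, (S)-2-aminopent-4-enoic acid | N[C@@H](CC=C)C(=O)O | starting material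
2 | (S)-2-hydroxypent-4-enoic acid | O[C@@H](CC=C)C(=O)O | intermediate
3 | (2S,5S)-2-tert-butyl-5-(prop-2-en-1-yl)-1,3-dioxolan-4-one (cis) | C=CC[C@@H]1O[C@H](C(C)(C)C)OC1=O | intermediate
4 | 3-bromo-2-(bromomethyl)prop-1-ene | C=C(CBr)CBr | starting material
5 | 4-(benzyloxy)-3-methoxybenzoic acid | COc1cc(C(=O)O)ccc1OCc1ccccc1 | starting material
6 | 2-(bromomethyl)prop-2-en-1-yl 4-(benzyloxy)-3-methoxybenzoate | COc1cc(C(=O)OCC(=C)CBr)ccc1OCc1ccccc1 | intermediate
7 | lithium enolate of 3 (acetal centre retained) | C=CCC1=C([O-])O[C@@H](C(C)(C)C)O1.[Li+] | intermediate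
8 | (2S,5R)-2-tert-butyl-5-(prop-2-en-1-yl)-5-{2-[(4-benzyloxy-3-methoxybenzoyl)oxymethyl]prop-2-en-1-yl}-1,3-dioxolan-4-one | COc1cc(C(=O)OCC(=C)C[C@@]2(CC=C)O[C@H](C(C)(C)C)OC2=O)ccc1OCc1ccccc1 | intermediate
9 | benzyl (R)-2-hydroxy-2-(prop-2-en-1-yl)-4-{[(4-benzyloxy-3-methoxybenzoyl)oxy]methyl}pent-4-enoate | COc1cc(C(=O)OCC(=C)C[C@](O)(CC=C)C(=O)OCc2ccccc2)ccc1OCc1ccccc1 | intermediate
10 | bis(1,2,4-trioxolane) of 9 (ozonide carbons unassigned) | COc1cc(C(=O)OCC2(C[C@](O)(CC3OCOO3)C(=O)OCc3ccccc3)OCOO2)ccc1OCc1ccccc1 | intermediate
11 | benzyl (R)-5-[(4-benzyloxy-3-methoxybenzoyl)oxy]-2-hydroxy-4-oxo-2-(2-oxoethyl)pentanoate | COc1cc(C(=O)OCC(=O)C[C@](O)(CC=O)C(=O)OCc2ccccc2)ccc1OCc1ccccc1 | intermediate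
12 | (E)-enamine of L-proline and the C3 ketone of 11 | OC(=O)[C@@H]1CCCN1/C(C[C@](O)(CC=O)C(=O)OCc1ccccc1)=C/OC(=O)c1ccc(OCc2ccccc2)c(OC)c1 | intermediate
13 | benzyl (1R,4S,5R)-4-[(4-benzyloxy-3-methoxybenzoyl)oxy]-1,5-dihydroxy-3-oxocyclohexane-1-carboxylate | COc1cc(C(=O)O[C@@H]2C(=O)C[C@@](O)(C(=O)OCc3ccccc3)C[C@H]2O)ccc1OCc1ccccc1 | intermediate
14 | 4-(benzyloxy)-3-methoxybenzaldehyde | COc1cc(C=O)ccc1OCc1ccccc1 | starting material
15 | O5 hemiacetal of 13 with 14 (samarium-bound in the flask, drawn neutral, hemiacetal carbon unassigned) | COc1cc(C(=O)O[C@@H]2C(=O)C[C@@](O)(C(=O)OCc3ccccc3)C[C@H]2OC(O)c2ccc(OCc3ccccc3)c(OC)c2)ccc1OCc1ccccc1 | intermediate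
16 | benzyl (1S,3R,4R,5R)-4,5-bis[(4-benzyloxy-3-methoxybenzoyl)oxy]-1,3-dihydroxycyclohexane-1-carboxylate | COc1cc(C(=O)O[C@@H]2[C@H](O)C[C@@](O)(C(=O)OCc3ccccc3)C[C@H]2OC(=O)c2ccc(OCc3ccccc3)c(OC)c2)ccc1OCc1ccccc1 | intermediate
17 | Burkinabin C | COc1cc(C(=O)O[C@@H]2[C@H](O)C[C@@](O)(C(=O)O)C[C@H]2OC(=O)c2ccc(O)c(OC)c2)ccc1O | target

Total step count: 9. Longest linear sequence: 8 steps (1, 2, 4, 5, 6, 7, 8, 9).

Steps most likely to fail

Step 7. Three things may go wrong:
- Enamine formation at the α-acyloxy ketone may be slow.
- Amine-promoted β-elimination of the C1 hydroxyl may start from the C3 or C5 enamine or iminium ion.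
- Facial selectivity may erode if the hydrogen-bond-donating C1 hydroxyl steers the aldehyde against the catalyst.

The fallback sets out from 11 and comes back to the route at 16. It replaces kinetic enamine control by an amine-free tandem aldol/Evans–Tishchenko reaction. Compound 11 and 14 (5 equiv) are treated with SmI3 (0.5 equiv) and 4 Å molecular sieves in THF at 0 °C to rt. The samarium aldolates interconvert by retro-aldol reaction, and only the irreversible hydride shift in 15 drains the equilibrium. That shift prefers the aldolate whose O4 substituent is equatorial in the hydride-transfer ring and whose axial C1 ester can act as a further ligand to trivalent samarium. This fallback makes no new compound (F0).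

Step 8. Five things may go wrong:
- The ring inversion that places O5 axial may slow the hydride shift.
- The axial tertiary C1 hydroxyl may then compete as the anchor and deliver hydride to the wrong face.
- Residual divalent samarium may cause reductive loss of the α-acyloxy group.
- O5 may lactonise onto the benzyl ester.
- The acyl group may migrate from O4 to O3.

The fallback sets out from 13 and comes back at 16, and it separates acylation from reduction. Acid 5 is converted with (COCl)2 and catalytic DMF into 4-(benzyloxy)-3-methoxybenzoyl chloride F1. This acylates only the secondary 5-OH in pyridine/CH2Cl2 at 0 °C to give benzyl 4,5-bis-O-[4-(benzyloxy)-3-methoxybenzoyl]-3-dehydroquinate F2. LiBH(s-Bu)3 in THF at −78 °C, quenched cold with AcOH, then reduces the ketone under steric approach control. The bulky hydride attacks equatorially, the axial trajectory being blocked by the axial C1 oxygen, and the axial 3-OH of 16 results.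

Step 5. The allylic vanillate may be lost by competing transesterification while the hindered dioxolanone opens. The fallback sets out from 8 and comes back at 9. It accepts the cleavage of both esters and rebuilds them one at a time.
- LiOH in THF/H2O gives (R)-2-hydroxy-4-(hydroxymethyl)-2-(prop-2-en-1-yl)pent-4-enoic acid F3, handled as its carboxylate, with recovery of 5.
- BnBr and KHCO3 in DMF give its benzyl ester F4.
- A Steglich esterification with 5 (EDC·HCl, catalytic DMAP, CH2Cl2, 0 °C) acylates only the primary allylic hydroxyl, the tertiary one being inert, to give 9.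

Further compounds
F0 | step 7 | none | none
F1 | step 8 | 4-(benzyloxy)-3-methoxybenzoyl chloride | COc1cc(C(=O)Cl)ccc1OCc1ccccc1
F2 | step 8 | benzyl 4,5-bis-O-[4-(benzyloxy)-3-methoxybenzoyl]-3-dehydroquinate | COc1cc(C(=O)O[C@@H]2C(=O)C[C@@](O)(C(=O)OCc3ccccc3)C[C@H]2OC(=O)c2ccc(OCc3ccccc3)c(OC)c2)ccc1OCc1ccccc1
F3 | step 5 | (R)-2-hydroxy-4-(hydroxymethyl)-2-(prop-2-en-1-yl)pent-4-enoic acid | C=CC[C@@](O)(CC(=C)CO)C(=O)O
F4 | step 5 | benzyl (R)-2-hydroxy-4-(hydroxymethyl)-2-(prop-2-en-1-yl)pent-4-enoate | C=CC[C@@](O)(CC(=C)CO)C(=O)OCc1ccccc1
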